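**Plan**

1. Retrosynthesis: remove the two O-methyl groups, then cut the quinone ring at the two bonds joining the C(OMe)–C(=O) pair to the two indolyl-bearing ring carbons, which gives dimethyl oxalate and a 1,4-bis(indolyl)butane-2,3-dione. The diketone is cut at its CO–CO bond into two indol-3-ylacetic esters, and the 2-methylbut-3-en-2-yl group is taken off indole C-2.
2. Enabling feature: the six-membered ring is a 2,5-dioxygenated 1,4-benzoquinone, the enol form of a cyclohexane-1,2,4,5-tetraone in which each indolyl-bearing carbon lies between two carbonyl carbons. Both are therefore enolate carbons of one α-diketone and can be acylated by the two ester carbons of one oxalate.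
3. Forward order: reverse prenylation of methyl indol-3-ylacetate at C-2; mixed acyloin coupling with a second indol-3-ylacetate (chain joined at CO–CO); oxidation to the diketone; closure of the only new ring (the quinone) by double Claisen condensation; O-methylation.
4. Stereochemistry: the target has no stereocentre and no configured double bond, so nothing has to be set.

Key step: step 5

Remark: 9-BBN (commercial THF solution of its dimer) and diazomethane (generated ex situ) are written as the monomeric reagents; hydroxyquinone 13 is drawn as one tautomer of a rapidly equilibrating set.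

**Route**

Step 1
Reactants: 1 9-borabicyclo[3.3.1]nonane (9-BBN); 2 3-methylbuta-1,2-diene
Product: 3 9-(3-methylbut-2-en-1-yl)-9-borabicyclo[3.3.1]nonane (B-prenyl-9-BBN)
Conditions: THF, 0 °C → rt; used as the solution
Reagents that add atoms: none
Why: Hydroboration of the unsubstituted terminal C=C of the 1,1-dimethylallene places boron on the CH2 carbon and gives the allylic borane, the established preparation of this reagent.

Step 2
Reactants: 4 methyl 2-(1H-indol-3-yl)acetate; 3 B-prenyl-9-BBN
Product: 6 methyl 2-[2-(2-methylbut-3-en-2-yl)-1H-indol-3-yl]acetate, via 3-chloroindolenine ester 5 (not isolated)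
Conditions: tBuOCl, Et3N, THF, −78 °C; then 3, −78 °C → rt; aq. NaHCO3
Reagents that add atoms: none
Why: Electrophilic chlorination at C-3 gives the 3-chloroindolenine 5, whose imine nitrogen binds the allylborane so that the prenyl group is transferred to C-2 through a six-membered transition state with allylic transposition (the quaternary carbon ends up on C-2), and loss of HCl re-aromatises the indole; this reverse prenylation is established for 3-alkylindoles such as tryptophan esters.

Step 3
Reactants: 6 methyl 2-[2-(2-methylbut-3-en-2-yl)-1H-indol-3-yl]acetate; 4 methyl 2-(1H-indol-3-yl)acetate (threefold excess)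
Product: 7 1-(1H-indol-3-yl)-4-[2-(2-methylbut-3-en-2-yl)-1H-indol-3-yl]-2,3-bis(trimethylsilyloxy)but-2-ene
Conditions: Na (dispersion, excess), TMSCl (excess), toluene, reflux; filtration; cold aq. NaHCO3; used crude
Reagents that add atoms: chlorotrimethylsilane, C[Si](C)(C)Cl
Why: Acyloin condensation with chlorotrimethylsilane trapping: electron transfer from sodium couples the two ester carbonyl carbons, and silylation of the enediolate and of the expelled methoxide keeps the acidic arylacetic esters from Claisen chemistry; cross-coupling is statistical, so the cheap ester 4 is used in excess to channel 6 into 7, which is carried on crude together with the symmetrical ether derived from 4 and separated at the diketone stage (N-silyl groups formed in the flask are lost in the bicarbonate wash).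

Step 4
Reactants: 7 bis(trimethylsilyloxy)butene
Product: 10 1-(1H-indol-3-yl)-4-[2-(2-methylbut-3-en-2-yl)-1H-indol-3-yl]butane-2,3-dione, via hydroxy ketone 8 (not isolated), via isomeric hydroxy ketone 9 (not isolated)
Conditions: Cu(OAc)2·H2O (2.2 equiv), AcOH–MeOH–H2O, 60 °C; chromatography
Reagents that add atoms: none
Why: Acidic methanolysis releases the enediol, which tautomerises to the two acyloins 8 and 9, and Cu(OAc)2 in aqueous acetic acid oxidises either α-hydroxy ketone to the 1,2-diketone (the classical acyloin-to-diketone oxidation) without touching the indoles or the terminal alkene; the cross-product 10 is separated here from the symmetrical diketones.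

Step 5
Reactants: 10 1-(1H-indol-3-yl)-4-[2-(2-methylbut-3-en-2-yl)-1H-indol-3-yl]butane-2,3-dione; 11 dimethyl oxalate
Product: 13 2,5-dihydroxy-3-(1H-indol-3-yl)-6-[2-(2-methylbut-3-en-2-yl)-1H-indol-3-yl]cyclohexa-2,5-diene-1,4-dione, via triketo ester 12 (not isolated)
Conditions: NaOMe (4 equiv), 11 (3 equiv), degassed MeOH–THF, 0 °C → rt, Ar; then 1 M HCl
Reagents that add atoms: none
Why: Methoxide converts 10 into a benzylic enolate (each CH2 lies between an indol-3-yl group and the diketone), which is C-acylated by dimethyl oxalate in an intermolecular Claisen condensation to give triketo ester 12 as its enolate; enolisation at the second indolylmethylene and a Dieckmann condensation on the remaining ester (6-exo-trig, the only ring closed) give the cyclohexane-1,2,4,5-tetraone, which tautomerises at once to the dianion of the 2,5-dihydroxy-1,4-benzoquinone, a doubly vinylogous carboxylate whose formation makes the sequence irreversible. The closest known reaction type is the double Claisen condensation of ketones carrying two acidic methylene groups (such as 1,3-diarylacetones) with dialkyl oxalates to cyclic polyketones. No stereocentre is formed. The step needs C- over O-acylation and six- over five-membered ring closure: O-acyl products and aldol adducts form reversibly under methoxide, while the enolised 1,3-dicarbonyl unit of 12 leaves the ester as the only electrophile for the second carbanion, so the material should funnel to the quinone dianion. Benzilic ester rearrangement of 10 is held back because the diketone is present as its enolate and the oxalate is in excess, and which methylene reacts first is immaterial because both sequences converge on 13.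

Step 6
Reactants: 13 2,5-dihydroxy-3-(1H-indol-3-yl)-6-[2-(2-methylbut-3-en-2-yl)-1H-indol-3-yl]cyclohexa-2,5-diene-1,4-dione
Product: 14 2,5-dimethoxy-3-(1H-indol-3-yl)-6-[2-(2-methylbut-3-en-2-yl)-1H-indol-3-yl]cyclohexa-2,5-diene-1,4-dione (CNP0103667.0)
Conditions: CH2N2, Et2O–MeOH, 0 °C
Reagents that add atoms: diazomethane, C=[N+]=[N-]
Why: The vinylogous carboxylic acid hydroxyls of the 2,5-dihydroxyquinone, far more acidic than the indole N–H groups, should be O-methylated by diazomethane to the 2,5-dimethoxy-1,4-benzoquinone, the classical conversion of dihydroxyquinones into their dimethyl ethers.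

**Compound list**

1 | 9-borabicyclo[3.3.1]nonane (9-BBN) | B1C2CCCC1CCC2 | starting material
2 | 3-methylbuta-1,2-diene | CC(C)=C=C | starting material
3 | 9-(3-methylbut-2-en-1-yl)-9-borabicyclo[3.3.1]nonane | CC(C)=CCB1C2CCCC1CCC2 | intermediate
4 | methyl 2-(1H-indol-3-yl)acetate | COC(=O)Cc1c[nH]c2ccccc12 | starting material
5 | methyl 2-(3-chloro-3H-indol-3-yl)acetate (racemic) | COC(=O)CC1(Cl)C=Nc2ccccc21 | intermediate (not isolated)
6 | methyl 2-[2-(2-methylbut-3-en-2-yl)-1H-indol-3-yl]acetate | COC(=O)Cc1c(C(C)(C)C=C)[nH]c2ccccc12 | intermediate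
7 | 1-(1H-indol-3-yl)-4-[2-(2-methylbut-3-en-2-yl)-1H-indol-3-yl]-2,3-bis(trimethylsilyloxy)but-2-ene (E/Z mixture, geometry not defined) | C=CC(C)(C)c1[nH]c2ccccc2c1CC(O[Si](C)(C)C)=C(O[Si](C)(C)C)Cc1c[nH]c2ccccc12 | intermediate
8 | 3-hydroxy-4-(1H-indol-3-yl)-1-[2-(2-methylbut-3-en-2-yl)-1H-indol-3-yl]butan-2-one (racemic) | C=CC(C)(C)c1[nH]c2ccccc2c1CC(=O)C(O)Cc1c[nH]c2ccccc12 | intermediate (not isolated)
9 | 3-hydroxy-1-(1H-indol-3-yl)-4-[2-(2-methylbut-3-en-2-yl)-1H-indol-3-yl]butan-2-one (racemic) | C=CC(C)(C)c1[nH]c2ccccc2c1CC(O)C(=O)Cc1c[nH]c2ccccc12 | intermediate (not isolated)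
10 | 1-(1H-indol-3-yl)-4-[2-(2-methylbut-3-en-2-yl)-1H-indol-3-yl]butane-2,3-dione | C=CC(C)(C)c1[nH]c2ccccc2c1CC(=O)C(=O)Cc1c[nH]c2ccccc12 | intermediate
11 | dimethyl oxalate | COC(=O)C(=O)OC | starting material
12 | methyl 3-(1H-indol-3-yl)-6-[2-(2-methylbut-3-en-2-yl)-1H-indol-3-yl]-2,4,5-trioxohexanoate (racemic, present as enolates) | COC(=O)C(=O)C(c1c[nH]c2ccccc12)C(=O)C(=O)Cc1c(C(C)(C)C=C)[nH]c2ccccc12 | intermediate (not isolated)
13 | 2,5-dihydroxy-3-(1H-indol-3-yl)-6-[2-(2-methylbut-3-en-2-yl)-1H-indol-3-yl]cyclohexa-2,5-diene-1,4-dione | C=CC(C)(C)c1[nH]c2ccccc2c1C1=C(O)C(=O)C(c2c[nH]c3ccccc23)=C(O)C1=O | intermediate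
14 | 2,5-dimethoxy-3-(1H-indol-3-yl)-6-[2-(2-methylbut-3-en-2-yl)-1H-indol-3-yl]cyclohexa-2,5-diene-1,4-dione | C=CC(C)(C)c1[nH]c2ccccc2c1C1=C(OC)C(=O)C(c2c[nH]c3ccccc23)=C(OC)C1=O | target

**Step count and risks**

Total step count: 6. Longest linear sequence: 6 (steps 1 to 6).

Steps most likely to fail, riskiest first:

Step 3. The coupling is not selective between the two esters, so homo-coupling of each competes with cross-coupling, and enolisation of the arylacetic esters or premature loss of the silyl ethers on handling may further erode the return. The fallback is a directed synthesis that sets out from 6 and comes back at 10. Commercial indole-3-pyruvic acid is treated with diazomethane, which should esterify the acid and methylate the enol to give methyl (Z)-3-(1H-indol-3-yl)-2-methoxyprop-2-enoate F1. The dilithio derivative of 6 (LiN(iPr)2, THF, −78 °C) is acylated by F1 (its N–H first removed with LiN(SiMe3)2) in a crossed Claisen condensation to give methyl 5-(1H-indol-3-yl)-4-methoxy-2-[2-(2-methylbut-3-en-2-yl)-1H-indol-3-yl]-3-oxopent-4-enoate F2. Krapcho dealkoxycarbonylation (LiCl, wet DMSO, 130 °C) should give (Z)-4-(1H-indol-3-yl)-3-methoxy-1-[2-(2-methylbut-3-en-2-yl)-1H-indol-3-yl]but-3-en-2-one F3, whose capped enol cannot lactonise. Mild hydrolysis of the enol ether (1 M HCl, THF, rt) then gives 10.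

Step 5. The enolisable α-diketone may be consumed by aldol self-condensation or benzilic ester rearrangement before C-acylation, or the sequence may stall at the open-chain stage. The fallback abandons ring construction, sets out from 3 and comes back at 13. Commercial indole is chlorinated with N-chlorosuccinimide to 3-chloro-1H-indole F4, which with 3 and Et3N should give 2-(2-methylbut-3-en-2-yl)-1H-indole F5 by the same allyl transfer as in step 2. F5 and tetrabromo-1,4-benzoquinone with Cs2CO3 in MeCN give, by addition–elimination at a bromine-bearing carbon, 2,3,5-tribromo-6-[2-(2-methylbut-3-en-2-yl)-1H-indol-3-yl]cyclohexa-2,5-diene-1,4-dione F6. Indole and Cs2CO3 then replace the bromide para to the first indolyl group to give 2,5-dibromo-3-(1H-indol-3-yl)-6-[2-(2-methylbut-3-en-2-yl)-1H-indol-3-yl]cyclohexa-2,5-diene-1,4-dione F7. NaOH in aqueous MeOH hydrolyses both vinylogous acyl bromides to 13.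

Step 2. The chloroindolenine 5 carries an acidic CH2CO2Me group, so base-induced loss of HCl toward the exocyclic alkylidene tautomer, or over-chlorination, may compete with allyl transfer. The fallback replaces the allylborane chemistry by cross-coupling, sets out from 4 and comes back at 6. Compound 4 is brominated at C-2 with N-bromosuccinimide (CH2Cl2, 0 °C) to methyl 2-(2-bromo-1H-indol-3-yl)acetate F8. A γ-selective Suzuki–Miyaura coupling with commercial 3-methylbut-2-enylboronic acid pinacol ester (Pd(OAc)2, bulky biarylphosphine ligand, K3PO4, THF–H2O) then installs the 2-methylbut-3-en-2-yl group to give 6.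

**Further compounds**

F1 | step 3 | methyl (Z)-3-(1H-indol-3-yl)-2-methoxyprop-2-enoate | COC(=O)/C(OC)=C/c1c[nH]c2ccccc12
F2 | step 3 | methyl 5-(1H-indol-3-yl)-4-methoxy-2-[2-(2-methylbut-3-en-2-yl)-1H-indol-3-yl]-3-oxopent-4-enoate (Z, racemic) | COC(=O)C(c1c(C(C)(C)C=C)[nH]c2ccccc12)C(=O)/C(OC)=C/c1c[nH]c2ccccc12
F3 | step 3 | (Z)-4-(1H-indol-3-yl)-3-methoxy-1-[2-(2-methylbut-3-en-2-yl)-1H-indol-3-yl]but-3-en-2-one | C=CC(C)(C)c1[nH]c2ccccc2c1CC(=O)/C(OC)=C/c1c[nH]c2ccccc12
F4 | step 5 | 3-chloro-1H-indole | Clc1c[nH]c2ccccc12
F5 | step 5 | 2-(2-methylbut-3-en-2-yl)-1H-indole | C=CC(C)(C)c1cc2ccccc2[nH]1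
F6 | step 5 | 2,3,5-tribromo-6-[2-(2-methylbut-3-en-2-yl)-1H-indol-3-yl]cyclohexa-2,5-diene-1,4-dione | C=CC(C)(C)c1[nH]c2ccccc2c1C1=C(Br)C(=O)C(Br)=C(Br)C1=O
F7 | step 5 | 2,5-dibromo-3-(1H-indol-3-yl)-6-[2-(2-methylbut-3-en-2-yl)-1H-indol-3-yl]cyclohexa-2,5-diene-1,4-dione | C=CC(C)(C)c1[nH]c2ccccc2c1C1=C(Br)C(=O)C(c2c[nH]c3ccccc23)=C(Br)C1=O
F8 | step 2 | methyl 2-(2-bromo-1H-indol-3-yl)acetate | COC(=O)Cc1c(Br)[nH]c2ccccc12
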